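**Plan**

- Eudesmane numbering is used (ring A = C1–C5 and C10, ring B = C5–C10, β = the face of the C10 methyl C14). The retrosynthesis removes in turn the C5–O bond of the hydroperoxide (ene reaction of a C4=C5 alkene), the angelate on O3, the C12 oxidation level (back to isopropenyl) and C4–C15 (methyl coupling on a 3,4-dione enol triflate), and then opens ring B at C9–C10 and C5–C6.
- Enabling feature: the quaternary carbon C10 (bearing C14) lies β to C4 within ring A. With a carbonyl at C4, ring A is 3-methylcyclohex-2-en-1-one, C10 is its acceptor carbon and C5 is the enolate carbon that closes ring B onto C6.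
- Forward, fragment: rhodium-catalysed addition of isopropenyl to furan-2(5H)-one sets C7, and the lactone is opened to a C6-chloro/C9-bromomagnesium reagent carrying C6–C9 and C11–C13. Copper-catalysed conjugate addition to the enone (ring A) and alkylation of the resulting enolate then close ring B in one flask.
- Forward, ring A (no protecting groups): C3 hydroxylation, oxidation to the Δ4-diosphenol, triflation and Stille methylation give (+)-α-cyperone. Allylic oxidation converts isopropenyl into the methyl acrylate; Luche reduction, angeloylation and a singlet-oxygen ene reaction finish the route.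
- Stereochemistry: C7 from the (S)-BINAP–rhodium catalyst, C10 from the chiral imidazolinium/Cu(OTf)2 catalyst, C3 from axial α-face hydride delivery to the enone, C5 from α-face attack of singlet oxygen anti to C14. The cis ring fusion formed in the annulation is transient.

Key step: step 7

Assumption: the (S)-BINAP–rhodium catalyst is taken to add to the butenolide with the facial sense known for cyclic enones (giving the S lactone), and the imidazolinium enantiomer is the one that delivers alkyl groups to the Si face of the enone β-carbon; should either sense be the reverse, the mirror-image ligand is used.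

**Route**

Step 1
Reactants: 1 furan-2(5H)-one; 2 isopropenylboronic acid pinacol ester
Product: 3 (S)-4-(prop-1-en-2-yl)dihydrofuran-2(3H)-one
Conditions: [Rh(OH)((S)-BINAP)]2 (3 mol % Rh), dioxane/H2O 10:1, 50 °C
Reagents that add atoms: none
Why: Hayashi–Miyaura reaction: the alkenyl group passes from boron to monovalent rhodium, the butenolide C=C inserts into the Rh–C bond on the face left open by (S)-BINAP (setting C7 as S) and water protonates the oxa-π-allyl rhodium to release the lactone.

Step 2
Reactants: 3 (S)-4-(prop-1-en-2-yl)dihydrofuran-2(3H)-one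
Product: 4 (S)-4-hydroxy-N-methoxy-N-methyl-3-(prop-1-en-2-yl)butanamide
Conditions: MeNH(OMe)·HCl, AlMe3, CH2Cl2, 0 °C → rt; Rochelle salt work-up
Reagents that add atoms: N,O-dimethylhydroxylamine hydrochloride, CNOC.Cl
Why: Aluminium amide aminolysis of a lactone: the amide reagent formed in the flask acylates at the carbonyl, so the ring opens to the N-methoxy-N-methylamide and the C6 hydroxyl is freed for separate activation without touching C7.

Step 3
Reactants: 4 (S)-4-hydroxy-N-methoxy-N-methyl-3-(prop-1-en-2-yl)butanamide
Product: 5 (S)-4-chloro-N-methoxy-N-methyl-3-(prop-1-en-2-yl)butanamide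
Conditions: PPh3, CCl4, CH2Cl2, 0 °C → rt
Reagents that add atoms: carbon tetrachloride, ClC(Cl)(Cl)Cl
Why: Appel reaction: chloride displaces the alkoxyphosphonium of the primary alcohol (SN2) under neutral conditions that spare the alkene, and any iminium lactone formed by amide participation should be reopened by chloride in the nonpolar medium.

Step 4
Reactants: 5 (S)-4-chloro-N-methoxy-N-methyl-3-(prop-1-en-2-yl)butanamide
Product: 7 (S)-4-chloro-3-(prop-1-en-2-yl)butan-1-ol, via (S)-4-chloro-3-(prop-1-en-2-yl)butanal 6 (not isolated)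
Conditions: i-Bu2AlH, THF, −78 °C; MeOH quench; then NaBH4, MeOH, 0 °C
Reagents that add atoms: none
Why: Hydride reduction of an N-methoxy-N-methylamide through its stable aluminium chelate, which releases aldehyde 6 on quenching and is reduced further by NaBH4 in the same flask, both hydrides leaving the primary chloride and the alkene untouched.

Step 5
Reactants: 7 (S)-4-chloro-3-(prop-1-en-2-yl)butan-1-ol
Product: 8 (S)-5-bromo-3-(chloromethyl)-2-methylpent-1-ene
Conditions: CBr4, PPh3, CH2Cl2, 0 °C
Reagents that add atoms: carbon tetrabromide, BrC(Br)(Br)Br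
Why: Appel bromination (SN2 on the alkoxyphosphonium) converts the unhindered C9 alcohol into the bromide under neutral conditions, before the 4-chloroalkanol can cyclise to a tetrahydrofuran.

Step 6
Reactants: 8 (S)-5-bromo-3-(chloromethyl)-2-methylpent-1-ene
Product: 9 [(S)-3-(chloromethyl)-4-methylpent-4-en-1-yl]magnesium bromide (titrated solution in Et2O)
Conditions: Mg turnings (activated with a crystal of I2), Et2O, 0 °C → rt
Reagents that add atoms: magnesium, [Mg]
Why: Grignard formation by chemoselective magnesium insertion into the C–Br bond, the C–Cl bond staying intact as in 4-chlorobutylmagnesium bromide, while closure to a cyclobutane (4-exo-tet) is slow at these temperatures.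

Step 7
Reactants: 9 [(S)-3-(chloromethyl)-4-methylpent-4-en-1-yl]magnesium bromide; 10 3-methylcyclohex-2-en-1-one
Product: 12 (5S,7R,10R)-15-noreudesm-11-en-4-one (cis-fused decalone), via bromomagnesium enolate 11 (not isolated)
Conditions: Cu(OTf)2 (3 mol %), 1-(1-hydroxy-4-methylpentan-2-yl)-3-mesityl-4,5-dihydroimidazolium hexafluorophosphate (4 mol %, enantiomer as assumed above), 9 (1.2 equiv), Et2O, slow addition of 10, −30 → 0 °C; then THF, DMPU, 50 °C; aq NH4Cl
Reagents that add atoms: none
Why: The species formed from Cu(OTf)2, the imidazolinium salt and the Grignard reagent is a monovalent copper alkoxy-carbene complex that takes up the alkyl group of 9, binds the enone as a π-complex, adds oxidatively at C10 to a trivalent copper intermediate and eliminates reductively to form C9–C10, releasing bromomagnesium enolate 11 with its double bond fixed at C4=C5. The closest known reactions are the copper/carbene-catalysed asymmetric conjugate addition of primary alkyl Grignard reagents to 3-methylcyclohex-2-en-1-one with trapping of the magnesium enolate, and conjugate addition–cycloalkylation annulations with ω-chloroalkyl Grignard reagents. On addition of DMPU and warming, C5 of 11 displaces the primary chloride at C6 (SN2) in a 6-exo-tet closure, with the enolate double bond exocyclic to the new ring, and ring B is formed. C10 is set by the catalyst (alkyl delivery to the Si face of the enone β-carbon, the C7 stereocentre of 9 being three atoms from magnesium and too remote to interfere), C7 is carried through unchanged, and C5 is set by the tether, which must reach the enolate π-face from an axial C10–C9 bond and so gives the cis-fused ring; that C5 centre is erased again in step 9 and is not critical. The step needs 1,4- over 1,2-addition (secured by copper catalysis in Et2O), survival of the C–Cl bond during the addition (primary chlorides are inert to the Grignard reagent and the copper catalyst at −30 to 0 °C) and C-alkylation at C5 instead of C3 or oxygen (secured by the regiospecific enolate and the six-membered transition state, closure through C3 requiring a bridged eight-membered ring).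

Step 8
Reactants: 12 (5S,7R,10R)-15-noreudesm-11-en-4-one
Product: 14 (5S,7R,10S)-3-hydroxy-15-noreudesm-11-en-4-one (both C3 epimers), via potassium C3-enolate 13 (not isolated)
Conditions: KN(SiMe3)2, THF, −78 °C; then 2-(phenylsulfonyl)-3-phenyloxaziridine, −78 °C; aq NH4Cl
Reagents that add atoms: 2-(phenylsulfonyl)-3-phenyloxaziridine, O=S(=O)(c1ccccc1)N1OC1c1ccccc1
Why: Kinetic enolate hydroxylation with an N-sulfonyloxaziridine: the hindered base removes a proton from the C3 methylene and not the ring-fusion C5–H next to quaternary C10, and the C3 configuration is irrelevant because it is erased in step 9.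

Step 9
Reactants: 14 (5S,7R,10S)-3-hydroxy-15-noreudesm-11-en-4-one
Product: 16 (7R,10S)-4-hydroxy-15-noreudesma-4,11-dien-3-one, via 15-noreudesm-11-ene-3,4-dione 15 (not isolated)
Conditions: Dess–Martin periodinane, NaHCO3, CH2Cl2, rt; then DBU (0.2 equiv), CH2Cl2, rt, under argon
Reagents that add atoms: none
Why: Dess–Martin oxidation of the α-ketol gives dione 15, which under base catalysis should enolise toward C5 to the tetrasubstituted conjugated Δ4-diosphenol, the favoured tautomer of 10-methyldecalin-3,4-diones (as in 4-hydroxy-Δ4-3-keto steroids), removing the transient C5 stereocentre.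

Step 10
Reactants: 16 (7R,10S)-4-hydroxy-15-noreudesma-4,11-dien-3-one
Product: 17 (7R,10S)-3-oxo-15-noreudesma-4,11-dien-4-yl trifluoromethanesulfonate
Conditions: Tf2O, pyridine, CH2Cl2, −78 → 0 °C
Reagents that add atoms: trifluoromethanesulfonic anhydride, O=S(=O)(OS(=O)(=O)C(F)(F)F)C(F)(F)F
Why: Enol triflate formation by O-sulfonylation of the enol hydroxyl with a weak base at low temperature should fix the C4=C5 double bond before the tautomers can exchange.

Step 11
Reactants: 17 (7R,10S)-3-oxo-15-noreudesma-4,11-dien-4-yl trifluoromethanesulfonate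
Product: 18 (+)-α-cyperone, (7R,10S)-eudesma-4,11-dien-3-one
Conditions: Me4Sn, Pd(PPh3)4 (5 mol %), LiCl, DMF, 90 °C
Reagents that add atoms: tetramethylstannane, C[Sn](C)(C)C
Why: Stille coupling: zerovalent palladium adds oxidatively into the electron-poor C4–OTf bond, chloride-assisted transmetalation transfers methyl from tin and reductive elimination installs C15, as known for α-triflyloxy enones.

Step 12
Reactants: 18 (+)-α-cyperone
Product: 19 (7R,10S)-12-hydroxyeudesma-4,11(13)-dien-3-one
Conditions: SeO2 (0.5 equiv), t-BuOOH, salicylic acid (cat.), CH2Cl2, rt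
Reagents that add atoms: tert-butyl hydroperoxide, CC(C)(C)OO (terminal oxidant; the oxygen is passed on by way of selenium dioxide, O=[Se]=O)
Why: SeO2-catalysed allylic oxidation (ene reaction followed by 2,3-sigmatropic shift) should attack only the electron-rich 1,1-disubstituted C11=C13 alkene at its methyl group, the conjugated C4=C5 bond being too electron-poor for the ene step.

Step 13
Reactants: 19 (7R,10S)-12-hydroxyeudesma-4,11(13)-dien-3-one
Product: 21 (7R,10S)-3-oxoeudesma-4,11(13)-dien-12-oic acid, via 3-oxoeudesma-4,11(13)-dien-12-al 20 (not isolated)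
Conditions: MnO2, CH2Cl2, rt; filter and concentrate; then NaClO2, NaH2PO4, 2-methyl-2-butene, t-BuOH/H2O, 0 °C → rt
Reagents that add atoms: sodium chlorite, [Na+].[O-]Cl=O
Why: MnO2 oxidation of the primary allylic alcohol followed by Pinnick oxidation of the crude, polymerisation-prone 2-substituted acrolein 20, with 2-methyl-2-butene scavenging HOCl so that the alkenes are spared.

Step 14
Reactants: 21 (7R,10S)-3-oxoeudesma-4,11(13)-dien-12-oic acid
Product: 22 methyl (7R,10S)-3-oxoeudesma-4,11(13)-dien-12-oate
Conditions: MeI, K2CO3, DMF, rt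
Reagents that add atoms: iodomethane, CI
Why: Carboxylate O-alkylation (SN2) under weak base gives the methyl ester and avoids the pyrazoline formation that diazoalkanes risk with acrylates.

Step 15
Reactants: 22 methyl (7R,10S)-3-oxoeudesma-4,11(13)-dien-12-oate
Product: 23 methyl (3S,7R,10S)-3-hydroxyeudesma-4,11(13)-dien-12-oate (3β-alcohol)
Conditions: NaBH4, CeCl3·7H2O, MeOH, −78 → −40 °C
Reagents that add atoms: none
Why: Luche reduction: the cerium-activated borohydride adds 1,2 to the enone carbonyl faster than it touches the acrylate, and hydride enters C3 axially from the α face as in Δ4-3-keto steroids, which should set the equatorial 3β-hydroxyl (3S).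

Step 16
Reactants: 23 methyl (3S,7R,10S)-3-hydroxyeudesma-4,11(13)-dien-12-oate; 24 angelic acid
Product: 26 methyl (3S,7R,10S)-3-angeloyloxyeudesma-4,11(13)-dien-12-oate, via angelic 2,4,6-trichlorobenzoic anhydride 25 (not isolated)
Conditions: 24, 2,4,6-trichlorobenzoyl chloride, Et3N, toluene, rt; then 23, toluene, 80 °C
Reagents that add atoms: none
Why: Yamaguchi-type esterification through mixed anhydride 25 without a nucleophilic catalyst: the alcohol attacks the unhindered angeloyl carbonyl, the absence of DMAP and strong base avoids Z to E isomerisation to the tiglate, and C3 keeps its configuration because its C–O bond is not broken.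

Step 17
Reactants: 26 methyl (3S,7R,10S)-3-angeloyloxyeudesma-4,11(13)-dien-12-oate
Product: 27 methyl (3S,5S,7R,10S)-3-angeloyloxy-5-hydroperoxyeudesma-4(15),11(13)-dien-12-oate (CNP0137897.1)
Conditions: O2, tetraphenylporphyrin (1 mol %), visible light, CH2Cl2, −20 °C
Reagents that add atoms: dioxygen, O=O
Why: Schenck ene reaction of singlet oxygen with the only electron-rich (tetrasubstituted) alkene: oxygen should approach the α face anti to the axial C14 methyl, bond to C5 and abstract a C15 hydrogen (C6 offers no axial hydrogen on the α face and the C3–H is deactivated by the ester), giving the 5α-hydroperoxide (5S) with the exocyclic C4=C15 bond while the acrylate and angelate double bonds are too electron-poor to react.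

**Compound list**

1 | furan-2(5H)-one | O=C1C=CCO1 | starting material
2 | isopropenylboronic acid pinacol ester, 4,4,5,5-tetramethyl-2-(prop-1-en-2-yl)-1,3,2-dioxaborolane | C=C(C)B1OC(C)(C)C(C)(C)O1 | starting material
3 | (S)-4-(prop-1-en-2-yl)dihydrofuran-2(3H)-one | C=C(C)[C@@H]1CC(=O)OC1 | intermediate
4 | (S)-4-hydroxy-N-methoxy-N-methyl-3-(prop-1-en-2-yl)butanamide | C=C(C)[C@@H](CO)CC(=O)N(C)OC | intermediate
5 | (S)-4-chloro-N-methoxy-N-methyl-3-(prop-1-en-2-yl)butanamide | C=C(C)[C@@H](CCl)CC(=O)N(C)OC | intermediate
6 | (S)-4-chloro-3-(prop-1-en-2-yl)butanal (not isolated) | C=C(C)[C@@H](CCl)CC=O | intermediate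
7 | (S)-4-chloro-3-(prop-1-en-2-yl)butan-1-ol | C=C(C)[C@@H](CCl)CCO | intermediate
8 | (S)-5-bromo-3-(chloromethyl)-2-methylpent-1-ene | C=C(C)[C@@H](CCl)CCBr | intermediate
9 | [(S)-3-(chloromethyl)-4-methylpent-4-en-1-yl]magnesium bromide | C=C(C)[C@@H](CCl)CC[Mg]Br | intermediate
10 | 3-methylcyclohex-2-en-1-one | CC1=CC(=O)CCC1 | starting material
11 | bromomagnesium (R)-3-[(S)-3-(chloromethyl)-4-methylpent-4-en-1-yl]-3-methylcyclohex-1-en-1-olate (not isolated) | C=C(C)[C@@H](CCl)CC[C@@]1(C)CCCC(O[Mg]Br)=C1 | intermediate
12 | (5S,7R,10R)-15-noreudesm-11-en-4-one, that is (4aR,7R,8aS)-4a-methyl-7-(prop-1-en-2-yl)octahydronaphthalen-1(2H)-one; cis-fused, 5β-H, 7β-isopropenyl, 10β-methyl | C=C(C)[C@@H]1CC[C@@]2(C)CCCC(=O)[C@H]2C1 | intermediate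
13 | potassium 15-noreudesma-3,11-dien-4-olate, the C3–C4 enolate of 12 (5β-H, 7β-isopropenyl, 10β-methyl; not isolated) | C=C(C)[C@@H]1CC[C@@]2(C)CCC=C([O-])[C@H]2C1.[K+] | intermediate
14 | (5S,7R,10S)-3-hydroxy-15-noreudesm-11-en-4-one, both C3 epimers | C=C(C)[C@@H]1CC[C@@]2(C)CCC(O)C(=O)[C@H]2C1 | intermediate
15 | (5S,7R,10S)-15-noreudesm-11-ene-3,4-dione (not isolated) | C=C(C)[C@@H]1CC[C@@]2(C)CCC(=O)C(=O)[C@H]2C1 | intermediate
16 | (7R,10S)-4-hydroxy-15-noreudesma-4,11-dien-3-one | C=C(C)[C@@H]1CC[C@@]2(C)CCC(=O)C(O)=C2C1 | intermediate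
17 | (7R,10S)-3-oxo-15-noreudesma-4,11-dien-4-yl trifluoromethanesulfonate | C=C(C)[C@@H]1CC[C@@]2(C)CCC(=O)C(OS(=O)(=O)C(F)(F)F)=C2C1 | intermediate
18 | (+)-α-cyperone, (7R,10S)-eudesma-4,11-dien-3-one | C=C(C)[C@@H]1CC[C@@]2(C)CCC(=O)C(C)=C2C1 | intermediate
19 | (7R,10S)-12-hydroxyeudesma-4,11(13)-dien-3-one | C=C(CO)[C@@H]1CC[C@@]2(C)CCC(=O)C(C)=C2C1 | intermediate
20 | (7R,10S)-3-oxoeudesma-4,11(13)-dien-12-al (not isolated) | C=C(C=O)[C@@H]1CC[C@@]2(C)CCC(=O)C(C)=C2C1 | intermediate
21 | (7R,10S)-3-oxoeudesma-4,11(13)-dien-12-oic acid | C=C(C(=O)O)[C@@H]1CC[C@@]2(C)CCC(=O)C(C)=C2C1 | intermediate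
22 | methyl (7R,10S)-3-oxoeudesma-4,11(13)-dien-12-oate | C=C(C(=O)OC)[C@@H]1CC[C@@]2(C)CCC(=O)C(C)=C2C1 | intermediate
23 | methyl (3S,7R,10S)-3-hydroxyeudesma-4,11(13)-dien-12-oate (3β-OH) | C=C(C(=O)OC)[C@@H]1CC[C@@]2(C)CC[C@H](O)C(C)=C2C1 | intermediate
24 | angelic acid, (Z)-2-methylbut-2-enoic acid | C/C=C(/C)C(=O)O | starting material
25 | angelic 2,4,6-trichlorobenzoic anhydride (not isolated) | C/C=C(/C)C(=O)OC(=O)c1c(Cl)cc(Cl)cc1Cl | intermediate
26 | methyl (3S,7R,10S)-3-[(Z)-2-methylbut-2-enoyloxy]eudesma-4,11(13)-dien-12-oate | C=C(C(=O)OC)[C@@H]1CC[C@@]2(C)CC[C@H](OC(=O)/C(C)=C\C)C(C)=C2C1 | intermediate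
27 | methyl (3S,5S,7R,10S)-3-[(Z)-2-methylbut-2-enoyloxy]-5-hydroperoxyeudesma-4(15),11(13)-dien-12-oate (3β-angelate, 5α-OOH, 7β-side chain, 10β-methyl) | C=C(C(=O)OC)[C@@H]1CC[C@@]2(C)CC[C@H](OC(=O)/C(C)=C\C)C(=C)[C@]2(OO)C1 | target

**Step count and risks**

Total: 17 steps. Longest linear sequence: 17 steps (1 → 27); 10 and 24 are commercial and enter at steps 7 and 16.

Steps most likely to fail:

Step 7. The bromomagnesium enolate may be too weak a nucleophile for the β-branched primary chloride, so that proton transfer, enolate equilibration or loss of HCl toward a diene outruns ring closure; the functionalised Grignard reagent may also lower the enantioselectivity at C10.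

Step 10. The diosphenol is an ambident enol; if tautomer exchange is faster than sulfonylation, or the Δ2 enol is the one trapped, a regioisomeric triflate results and the methyl group of step 11 ends up on the wrong carbon. The fallback introduces C15 by carbonyl addition instead of cross-coupling. Setting out from 14, MeMgBr with CeCl3 in THF at −78 °C adds to the C4 ketone to give eudesm-11-ene-3,4-diol F1 as a mixture at C3 and C4. Parikh–Doering oxidation of the secondary hydroxyl gives 4-hydroxyeudesm-11-en-3-one F2. Dehydration of this tertiary α-ketol with SOCl2 in pyridine, as practised for 5-hydroxy-6-keto steroids, should give the conjugated tetrasubstituted enone, and the route is rejoined at 18.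

Step 17. The acyloxy-substituted alkene may react slowly, and on prolonged irradiation site and face selectivity can erode (attack on the β face with abstraction of a C6 hydrogen, or abstraction of the C3 hydrogen) while the allylic hydroperoxide decomposes by Hock-type cleavage. The fallback oxygenates a more electron-rich, non-hydrogen-bonding substrate and adds the angelate afterwards. Setting out from 23, silylation (t-BuMe2SiCl, imidazole, DMF) gives methyl 3β-(tert-butyldimethylsilyloxy)eudesma-4,11(13)-dien-12-oate F3. Photooxygenation as in step 17 gives methyl 3β-(tert-butyldimethylsilyloxy)-5α-hydroperoxyeudesma-4(15),11(13)-dien-12-oate F4. The hydroperoxide is masked with 2-methoxypropene and pyridinium p-toluenesulfonate as the peroxyketal methyl 3β-(tert-butyldimethylsilyloxy)-5α-[(2-methoxypropan-2-yl)peroxy]eudesma-4(15),11(13)-dien-12-oate F5. Desilylation with n-Bu4NF buffered with AcOH gives methyl 3β-hydroxy-5α-[(2-methoxypropan-2-yl)peroxy]eudesma-4(15),11(13)-dien-12-oate F6. Esterification with 24 under the conditions of step 16 gives methyl 3β-angeloyloxy-5α-[(2-methoxypropan-2-yl)peroxy]eudesma-4(15),11(13)-dien-12-oate F7. Mild acid (AcOH/THF/H2O, rt) removes the peroxyketal and the route ends at 27.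

Further compounds
F1 | step 10 | eudesm-11-ene-3,4-diol (mixture at C3 and C4; 5β-H, 7β-isopropenyl, 10β-methyl) | C=C(C)[C@@H]1CC[C@@]2(C)CCC(O)C(C)(O)[C@H]2C1
F2 | step 10 | 4-hydroxyeudesm-11-en-3-one (C4 epimers; 5β-H, 7β-isopropenyl, 10β-methyl) | C=C(C)[C@@H]1CC[C@@]2(C)CCC(=O)C(C)(O)[C@H]2C1
F3 | step 17 | methyl 3β-(tert-butyldimethylsilyloxy)eudesma-4,11(13)-dien-12-oate | C=C(C(=O)OC)[C@@H]1CC[C@@]2(C)CC[C@H](O[Si](C)(C)C(C)(C)C)C(C)=C2C1
F4 | step 17 | methyl 3β-(tert-butyldimethylsilyloxy)-5α-hydroperoxyeudesma-4(15),11(13)-dien-12-oate | C=C(C(=O)OC)[C@@H]1CC[C@@]2(C)CC[C@H](O[Si](C)(C)C(C)(C)C)C(=C)[C@]2(OO)C1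
F5 | step 17 | methyl 3β-(tert-butyldimethylsilyloxy)-5α-[(2-methoxypropan-2-yl)peroxy]eudesma-4(15),11(13)-dien-12-oate | C=C(C(=O)OC)[C@@H]1CC[C@@]2(C)CC[C@H](O[Si](C)(C)C(C)(C)C)C(=C)[C@]2(OOC(C)(C)OC)C1
F6 | step 17 | methyl 3β-hydroxy-5α-[(2-methoxypropan-2-yl)peroxy]eudesma-4(15),11(13)-dien-12-oate | C=C(C(=O)OC)[C@@H]1CC[C@@]2(C)CC[C@H](O)C(=C)[C@]2(OOC(C)(C)OC)C1
F7 | step 17 | methyl 3β-angeloyloxy-5α-[(2-methoxypropan-2-yl)peroxy]eudesma-4(15),11(13)-dien-12-oate | C=C(C(=O)OC)[C@@H]1CC[C@@]2(C)CC[C@H](OC(=O)/C(C)=C\C)C(=C)[C@]2(OOC(C)(C)OC)C1
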